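**Retrosynthetic overview**

1. The two esters and the C8–C9 bond are disconnected: the seven-membered ring (C4–C5–C6–C7–C8–C9–C10) is closed last, by an intramolecular aldol–Tishchenko reaction between a C9 aldehyde on C10 and a C7 methyl ketone on C6, with tiglaldehyde as hydride donor.
2. Enabling feature: C6 and C10 are both quaternary and their carbonyl arms sit cis-1,3 on the cyclobutane (on C5 and C10, face opposite the C1–C3 bridge), so C8 is the only enolisable carbon between them. The trans-1,3-diol with two different esters at C9/C7 is the pattern an aldol–Tishchenko reaction delivers.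
3. The C6–C7–C8 arm is grown from the cyclobutanone carbonyl (C5) by olefination and hydrogenation directed by the C1 hydroxyl; the same C1 carbinol later becomes the enone.
4. The bicyclo[3.1.1] core (four- and six-membered rings in one step) comes from a crossed intramolecular vinylketene–alkene [2+2] of an acyclic (5S)-dienoic acid. Its one stereocentre (future C1, from a catalytic asymmetric vinylogous Mukaiyama aldol) controls C4, C10 and C11 and is later oxidised away.
5. Ring order: cyclobutane and cyclohexane together (step 7), seven-membered ring last (step 15).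

Key step: step 15

Locants: the longipinane numbering of the target is used for ring compounds: C1 ketone, C2=C3 (methyl on C3), C4 and C11 bridgeheads, C5 cyclobutane CH, C6 CMe2, C7 (O-isovaleryl), C8, C9 (O-tigloyl), C10 quaternary cyclobutane carbon.

Assumption: the facial sense of the chiral catalyst of step 5 is taken as written; if it proves opposite, the antipodal catalyst is used without other change. In step 15 the catalyst enantiomer that furnishes 9R is the one used.

**Route**

Step 1
Reactants: 1 1-[(tert-butyldimethylsilyl)oxy]propan-2-one; 2 triethyl phosphonoacetate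
Product: 3 ethyl (2E)-4-[(tert-butyldimethylsilyl)oxy]-3-methylbut-2-enoate
Conditions: NaH, THF, 0 °C to rt; E isomer separated by chromatography
Reagents that add atoms: none
Why: Horner–Wadsworth–Emmons olefination of the α-silyloxy ketone, in which the ester should settle trans to the larger CH2OTBS group and the minor Z isomer is removed.

Step 2
Reactants: 3 ethyl (2E)-4-[(tert-butyldimethylsilyl)oxy]-3-methylbut-2-enoate
Product: 4 (2E)-4-[(tert-butyldimethylsilyl)oxy]-3-methylbut-2-en-1-ol
Conditions: iBu2AlH, CH2Cl2, −78 °C; aq. potassium sodium tartrate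
Reagents that add atoms: none
Why: 1,2-reduction of the conjugated ester by the aluminium hydride (DIBAL reduction) should leave the alkene geometry and the silyl ether untouched.

Step 3
Reactants: 4 (2E)-4-[(tert-butyldimethylsilyl)oxy]-3-methylbut-2-en-1-ol
Product: 5 (2E)-4-[(tert-butyldimethylsilyl)oxy]-3-methylbut-2-enal
Conditions: MnO2, CH2Cl2, rt
Reagents that add atoms: none
Why: allylic oxidation with activated MnO2 is selective for the allylic alcohol and should not isomerise the E alkene.

Step 4
Reactants: 6 tert-butyl 3-methylbut-2-enoate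
Product: 7 (1Z)-1-tert-butoxy-1-[(tert-butyldimethylsilyl)oxy]-3-methylbuta-1,3-diene
Conditions: LiN(iPr)2, THF, −78 °C; tBuMe2SiCl, DMPU, −78 °C to rt
Reagents that add atoms: tert-butyldimethylsilyl chloride, CC(C)(C)[Si](C)(C)Cl
Why: γ-deprotonation of the senecioate and O-silylation of the extended enolate (silyl ketene acetal formation) gives the dienolate for the vinylogous aldol; its double-bond geometry has no bearing on the product.

Step 5
Reactants: 5 (2E)-4-[(tert-butyldimethylsilyl)oxy]-3-methylbut-2-enal; 7 (1Z)-1-tert-butoxy-1-[(tert-butyldimethylsilyl)oxy]-3-methylbuta-1,3-diene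
Product: 8 tert-butyl (2E,5S,6E)-8-[(tert-butyldimethylsilyl)oxy]-5-hydroxy-3,7-dimethylocta-2,6-dienoate
Conditions: SiCl4, (S,S)-bisphosphoramide catalyst 1,5-bis{methyl[3,5-dimethyl-4-oxido-3,5-dihydro-4H-dinaphtho[2,1-d:1',2'-f][1,3,2]diazaphosphepin-4-yl]amino}pentane (5 mol%), iPr2NEt (10 mol%), CH2Cl2, −78 °C; aq. NaHCO3
Reagents that add atoms: none
Why: catalytic enantioselective vinylogous Mukaiyama aldol reaction (Lewis-base-activated SiCl4), in which the chiral silicon cation activates the enal, the dienolate attacks through its γ-carbon on the Si face, and the catalyst sets the carbinol centre 5S (future C1).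

Step 6
Reactants: 8 tert-butyl (2E,5S,6E)-8-[(tert-butyldimethylsilyl)oxy]-5-hydroxy-3,7-dimethylocta-2,6-dienoate
Product: 10 (2E,5S,6E)-8-[(tert-butyldimethylsilyl)oxy]-3,7-dimethyl-5-[(triethylsilyl)oxy]octa-2,6-dienoic acid, via triethylsilyl ester 9 (not isolated)
Conditions: Et3SiOTf, 2,6-lutidine, CH2Cl2, 0 °C to rt; pH 7 buffer, THF
Reagents that add atoms: triethylsilyl trifluoromethanesulfonate, CC[Si](CC)(CC)OS(=O)(=O)C(F)(F)F
Why: the silyl triflate silylates the alcohol and converts the tert-butyl ester into the labile silyl ester (silyl triflate cleavage of tert-butyl esters), which hydrolyses on work-up while both silyl ethers remain.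

Step 7
Reactants: 10 (2E,5S,6E)-8-[(tert-butyldimethylsilyl)oxy]-3,7-dimethyl-5-[(triethylsilyl)oxy]octa-2,6-dienoic acid
Product: 13 bicyclo[3.1.1]heptan-6-one bearing 2-OTES; 4-methylidene; 7-methyl; 7-CH2OTBS (longipinane C5 ketone), via acid chloride 11 (not isolated), via vinylketene 12 (not isolated)
Conditions: 1-chloro-N,N,2-trimethylprop-1-en-1-amine, CH2Cl2, 0 °C to rt; then slow addition to Et3N, toluene, 110 °C, high dilution
Reagents that add atoms: none
Why: crossed intramolecular [2+2] cycloaddition of a vinylketene with a trisubstituted alkene, in which the alkene CH bonds to the ketene carbonyl carbon and the ring closes at the more substituted carbon, the E geometry places the C10 methyl syn and CH2OTBS anti to the new three-carbon bridge, and A(1,3) strain with that methyl keeps the carbinol hydrogen in the alkene plane so the ketene adds to one face only and fixes C4, C10 and C11.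

Step 8
Reactants: 13 bicyclic cyclobutanone; 2 triethyl phosphonoacetate
Product: 14 ethyl 2-(bicyclo[3.1.1]heptan-6-ylidene)acetate bearing 2-OTES; 4-methylidene; 7-methyl; 7-CH2OTBS
Conditions: NaH, THF, 0 to 65 °C
Reagents that add atoms: none
Why: Horner–Wadsworth–Emmons olefination of the strained cyclobutanone, which cannot enolise because both α-carbons are bridgeheads; the geometry of the exocyclic enoate is of no consequence.

Step 9
Reactants: 14 exocyclic enoate with C1 OTES
Product: 15 exocyclic enoate with free C1 hydroxyl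
Conditions: pyridinium p-toluenesulfonate (cat.), EtOH, 0 °C
Reagents that add atoms: none
Why: acid-catalysed ethanolysis (selective desilylation) should remove the secondary triethylsilyl ether well before the primary TBS ether.

Step 10
Reactants: 15 exocyclic enoate with free C1 hydroxyl
Product: 16 ethyl 2-[7-{[(tert-butyldimethylsilyl)oxy]methyl}-2-hydroxy-4,7-dimethylbicyclo[3.1.1]heptan-6-yl]acetate
Conditions: H2 (1–4 atm), [Ir(cod)(PCy3)(py)]PF6 (10 mol%), CH2Cl2, rt
Reagents that add atoms: none
Why: hydroxyl-directed homogeneous hydrogenation, in which the C1 hydroxyl lying over one face of the exocyclic alkene binds iridium and delivers hydrogen there while CH2OTBS screens the other face, so C5 gains its hydrogen on the side of the C1–C3 bridge and the acetate arm points to the C10 side; the C3 methylidene (or any endocyclic isomer from step 7) is reduced in the same operation from the hydroxyl face.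

Step 11
Reactants: 16 hydroxy ester
Product: 18 ethyl 2-[7-{[(tert-butyldimethylsilyl)oxy]methyl}-2-hydroxy-4,7-dimethylbicyclo[3.1.1]heptan-6-yl]-2-methylpropanoate, via monomethyl ester 17 (not isolated)
Conditions: LiN(iPr)2, THF/DMPU, −78 °C, MeI; repeated in the same flask, −78 to −30 °C
Reagents that add atoms: iodomethane, CI
Why: two successive ester enolate alkylations build the C6 gem-dimethyl group; the lithium alkoxide at C1 should not be methylated at low temperature.

Step 12
Reactants: 18 gem-dimethyl ester
Product: 19 3-[7-{[(tert-butyldimethylsilyl)oxy]methyl}-2-hydroxy-4,7-dimethylbicyclo[3.1.1]heptan-6-yl]-3-methylbutan-2-one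
Conditions: Me3SiCH2Li, pentane/THF, 0 °C to rt; MeOH; aq. NH4Cl
Reagents that add atoms: (trimethylsilyl)methyllithium, [Li]C[Si](C)(C)C
Why: addition of the silylmethyl-lithium to the non-enolisable ester stops at the enolate of the α-silyl ketone, and methanolysis of the C–Si bond gives the methyl ketone (ester-to-methyl-ketone conversion through an α-silyl ketone).

Step 13
Reactants: 19 silyl ether methyl ketone
Product: 20 3-[2-hydroxy-7-(hydroxymethyl)-4,7-dimethylbicyclo[3.1.1]heptan-6-yl]-3-methylbutan-2-one
Conditions: HF·pyridine, pyridine, THF, 0 °C to rt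
Reagents that add atoms: none
Why: fluoride cleavage of the primary TBS ether (desilylation) under buffered conditions that cannot trigger enolisation.

Step 14
Reactants: 20 diol methyl ketone
Product: 22 1,7-dioxo-8,9-secolongipin-2-en-9-al, via saturated keto aldehyde 21 (not isolated)
Conditions: 2-iodoxybenzoic acid (IBX), DMSO, rt then 75 °C
Reagents that add atoms: none
Why: IBX oxidises both alcohols and, on warming, dehydrogenates the C1 ketone (IBX ketone dehydrogenation), which can only go toward C2–C3 because C11 is a bridgehead, the aldehyde has no α-hydrogen and the methyl ketone has no β-hydrogen.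

Step 15
Reactants: 22 1,7-dioxo-8,9-secolongipin-2-en-9-al; 23 (2E)-2-methylbut-2-enal (tiglaldehyde)
Product: 25 (7R,9R)-7-hydroxy-9-[(2E)-2-methylbut-2-enoyloxy]longipin-2-en-1-one, via aldol 24 (not isolated)
Conditions: LaLi3[1,1'-binaphthalene-2,2'-diolate]3 (20 mol%) of the required handedness, LiOTf (60 mol%), 23 (3 equiv), THF, 0.02 M, rt
Reagents that add atoms: none
Why: Proposed new method: a ring-closing, catalyst-controlled crossed aldol–Tishchenko reaction, in which the lanthanum binaphthoxide enolises the C7 methyl ketone at C8, the enolate adds reversibly to the C9 aldehyde, the lanthanum aldolate adds to tiglaldehyde, and a hydride shift from that hemiacetal to the C7 ketone through a six-membered transition state gives the C9 tiglate and the C7 alkoxide. The closest known reactions are the direct catalytic asymmetric aldol–Tishchenko reaction of a ketone with two equivalents of one aldehyde under the same lanthanum–lithium binaphthoxide catalysis and the SmI2-catalysed Evans–Tishchenko reduction of β-hydroxy ketones; new here are the intramolecular aldol partner, the ring size and a second, different aldehyde as hydride donor. The seven-membered ring closes by a 7-(enolexo)-exo-trig aldol between two arms held cis-1,3 on the cyclobutane. C9 is set by the catalyst: the two aldol epimers interconvert by retro-aldol and only the hemiacetal matched to the binaphthoxide should transfer hydride quickly (dynamic kinetic resolution, needed because the aldehyde faces differ only through the remote enone), and C7 is set 1,3-anti to C9 because hydride arrives from the face of the C9 oxygen. Chemoselectivity rests on the substrate: both aldehydes are non-enolisable, C6 and C10 are quaternary, the enone offers only a γ-methyl that cannot reach C9, and acyl migration from O9 to O7 is blocked across the trans-diol of the rigid ring.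

Step 16
Reactants: 25 (7R,9R)-7-hydroxy-9-[(2E)-2-methylbut-2-enoyloxy]longipin-2-en-1-one; 26 3-methylbutanoyl chloride
Product: 27 (4R,5S,7R,9R,10R,11R)-7-(3-methylbutanoyloxy)-9-[(2E)-2-methylbut-2-enoyloxy]longipin-2-en-1-one (target)
Conditions: 4-(dimethylamino)pyridine (cat.), pyridine, CH2Cl2, 0 to 40 °C
Reagents that add atoms: none
Why: nucleophile-catalysed acylation (acyl transfer through the acylpyridinium) of the hindered C7 alcohol; no stereocentre is touched and the tiglate is stable under these conditions.

**Compound list**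

1 | 1-[(tert-butyldimethylsilyl)oxy]propan-2-one | CC(=O)CO[Si](C)(C)C(C)(C)C | starting material
2 | triethyl phosphonoacetate | CCOC(=O)CP(=O)(OCC)OCC | starting material
3 | ethyl (2E)-4-[(tert-butyldimethylsilyl)oxy]-3-methylbut-2-enoate | CCOC(=O)/C=C(\C)CO[Si](C)(C)C(C)(C)C | intermediate
4 | (2E)-4-[(tert-butyldimethylsilyl)oxy]-3-methylbut-2-en-1-ol | OC/C=C(\C)CO[Si](C)(C)C(C)(C)C | intermediate
5 | (2E)-4-[(tert-butyldimethylsilyl)oxy]-3-methylbut-2-enal | O=C/C=C(\C)CO[Si](C)(C)C(C)(C)C | intermediate
6 | tert-butyl 3-methylbut-2-enoate | CC(C)=CC(=O)OC(C)(C)C | starting material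
7 | (1Z)-1-tert-butoxy-1-[(tert-butyldimethylsilyl)oxy]-3-methylbuta-1,3-diene | C=C(C)/C=C(\O[Si](C)(C)C(C)(C)C)OC(C)(C)C | intermediate
8 | tert-butyl (2E,5S,6E)-8-[(tert-butyldimethylsilyl)oxy]-5-hydroxy-3,7-dimethylocta-2,6-dienoate | CC(C)(C)OC(=O)/C=C(\C)C[C@H](O)/C=C(\C)CO[Si](C)(C)C(C)(C)C | intermediate
9 | triethylsilyl ester of acid 10 (not isolated) | CC[Si](CC)(CC)OC(=O)/C=C(\C)C[C@H](O[Si](CC)(CC)CC)/C=C(\C)CO[Si](C)(C)C(C)(C)C | intermediate
10 | (2E,5S,6E)-8-[(tert-butyldimethylsilyl)oxy]-3,7-dimethyl-5-[(triethylsilyl)oxy]octa-2,6-dienoic acid | OC(=O)/C=C(\C)C[C@H](O[Si](CC)(CC)CC)/C=C(\C)CO[Si](C)(C)C(C)(C)C | intermediate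
11 | acid chloride of 10 (not isolated) | ClC(=O)/C=C(\C)C[C@H](O[Si](CC)(CC)CC)/C=C(\C)CO[Si](C)(C)C(C)(C)C | intermediate
12 | vinylketene, (5S,6E)-configured (not isolated) | O=C=CC(=C)C[C@H](O[Si](CC)(CC)CC)/C=C(\C)CO[Si](C)(C)C(C)(C)C | intermediate
13 | 7-{[(tert-butyldimethylsilyl)oxy]methyl}-7-methyl-4-methylidene-2-[(triethylsilyl)oxy]bicyclo[3.1.1]heptan-6-one; OTES on the side of the carbonyl bridge, 7-methyl on the side of the three-carbon bridge | CC(C)(C)[Si](C)(C)OC[C@@]1(C)[C@@H]2[C@@H](O[Si](CC)(CC)CC)CC(=C)[C@H]1C2=O | intermediate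
14 | ethyl 2-(6-ylidene)acetate of 13; drawn with the ester on the side of C4 (longipinane), geometry irrelevant | CC(C)(C)[Si](C)(C)OC[C@@]1(C)[C@@H]2[C@@H](O[Si](CC)(CC)CC)CC(=C)[C@H]1/C2=C\C(=O)OCC | intermediate
15 | exocyclic enoate with free C1 hydroxyl | CC(C)(C)[Si](C)(C)OC[C@@]1(C)[C@@H]2[C@@H](O)CC(=C)[C@H]1/C2=C\C(=O)OCC | intermediate
16 | ethyl 2-[7-{[(tert-butyldimethylsilyl)oxy]methyl}-2-hydroxy-4,7-dimethylbicyclo[3.1.1]heptan-6-yl]acetate; C5–H on the side of the C1–C3 bridge, arm cis to CH2OTBS, C3 methyl on the side of C10 | CC(C)(C)[Si](C)(C)OC[C@@]1(C)[C@@H]2[C@@H](O)C[C@H](C)[C@H]1[C@@H]2CC(=O)OCC | intermediate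
17 | monomethylated ester, either C6 epimer (not isolated) | CC(C)(C)[Si](C)(C)OC[C@@]1(C)[C@@H]2[C@@H](O)C[C@H](C)[C@H]1[C@@H]2C(C)C(=O)OCC | intermediate
18 | gem-dimethyl ester | CC(C)(C)[Si](C)(C)OC[C@@]1(C)[C@@H]2[C@@H](O)C[C@H](C)[C@H]1[C@@H]2C(C)(C)C(=O)OCC | intermediate
19 | methyl ketone with C9 OTBS and C1 hydroxyl | CC(C)(C)[Si](C)(C)OC[C@@]1(C)[C@@H]2[C@@H](O)C[C@H](C)[C@H]1[C@@H]2C(C)(C)C(C)=O | intermediate
20 | 3-[2-hydroxy-7-(hydroxymethyl)-4,7-dimethylbicyclo[3.1.1]heptan-6-yl]-3-methylbutan-2-one | OC[C@@]1(C)[C@@H]2[C@@H](O)C[C@H](C)[C@H]1[C@@H]2C(C)(C)C(C)=O | intermediate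
21 | 1,7-dioxo-8,9-secolongipinan-9-al (not isolated) | O=C[C@@]1(C)[C@@H]2C(=O)C[C@H](C)[C@H]1[C@@H]2C(C)(C)C(C)=O | intermediate
22 | 1,7-dioxo-8,9-secolongipin-2-en-9-al | O=C[C@@]1(C)[C@@H]2C(=O)C=C(C)[C@H]1[C@@H]2C(C)(C)C(C)=O | intermediate
23 | (2E)-2-methylbut-2-enal (tiglaldehyde) | C/C=C(\C)C=O | starting material
24 | (9R)-9-hydroxylongipin-2-ene-1,7-dione (not isolated) | O[C@@H]1CC(=O)C(C)(C)[C@@H]2[C@H]3C(=O)C=C(C)[C@@H]2[C@]31C | intermediate
25 | (7R,9R)-7-hydroxy-9-[(2E)-2-methylbut-2-enoyloxy]longipin-2-en-1-one | C/C=C(\C)C(=O)O[C@@H]1C[C@@H](O)C(C)(C)[C@@H]2[C@H]3C(=O)C=C(C)[C@@H]2[C@]31C | intermediate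
26 | 3-methylbutanoyl chloride | CC(C)CC(Cl)=O | starting material
27 | (4R,5S,7R,9R,10R,11R)-7-(3-methylbutanoyloxy)-9-[(2E)-2-methylbut-2-enoyloxy]longipin-2-en-1-one | C/C=C(\C)C(=O)O[C@@H]1C[C@@H](OC(=O)CC(C)C)C(C)(C)[C@@H]2[C@H]3C(=O)C=C(C)[C@@H]2[C@]31C | target

**Count and risks**

Total steps: 16. Longest linear sequence: 15 (steps 1–3 and 5–16; step 4 prepares the dienolate).

Steps most likely to fail:

Step 15 (the one step beyond known chemistry). Intermolecular aldol or Tishchenko reactions of tiglaldehyde may outrun the ring closure, and catalyst control over the C9 configuration may be weak. The fallback sets out from 22 and returns at 25 by two known reactions. An antipode of chlorodiisopinocampheylborane (Ipc2BCl) with Et3N in CH2Cl2 at −78 °C forms the boron enolate of the C7 methyl ketone, which should close onto the C9 aldehyde under reagent control; oxidative work-up gives isolated aldol 24. Samarium diiodide (SmI2, catalytic, pre-mixed with 23) and 23 in THF at −10 °C then carry out the Evans–Tishchenko reduction to 25. No compound outside the list is made (F0).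

Step 7. The doubly allylically oxygenated alkene may react too slowly with the ketene, so that ketene dimerisation takes over, and facial selectivity may erode at 110 °C. The fallback sets out from 10 and returns at 13 through a more electrophilic cumulene. Acid 10 is deconjugated through its dianion (LiN(iPr)2, THF, −78 °C, kinetic protonation) to (5S,6E)-8-[(tert-butyldimethylsilyl)oxy]-7-methyl-3-methylidene-5-[(triethylsilyl)oxy]oct-6-enoic acid F1. Coupling with pyrrolidine gives the pyrrolidine amide F2. Tf2O and 2,4,6-collidine in 1,2-dichloroethane at 80 °C generate the keteniminium ion, whose intramolecular [2+2] cycloaddition gives the cyclobutaniminium triflate F3; aqueous NaHCO3 hydrolyses it to 13.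

Step 8. Addition of the phosphonate anion to a carbonyl screened on both faces (OTES above, CH2OTBS below) may be too slow. The fallback sets out from 13 and returns at 14. Reformatsky addition of the small zinc enolate (Zn, ethyl bromoacetate, THF, reflux) gives the tertiary β-hydroxy ester F4 (either C5 epimer). Dehydration with the Burgess reagent can only go toward the exocyclic position, because both ring neighbours are bridgeheads, and gives 14.

Further compounds
F0 | step 15 | none | none
F1 | step 7 | (5S,6E)-8-[(tert-butyldimethylsilyl)oxy]-7-methyl-3-methylidene-5-[(triethylsilyl)oxy]oct-6-enoic acid | OC(=O)CC(=C)C[C@H](O[Si](CC)(CC)CC)/C=C(\C)CO[Si](C)(C)C(C)(C)C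
F2 | step 7 | pyrrolidine amide of F1 | O=C(CC(=C)C[C@H](O[Si](CC)(CC)CC)/C=C(\C)CO[Si](C)(C)C(C)(C)C)N1CCCC1
F3 | step 7 | cyclobutaniminium triflate corresponding to 13 | CC(C)(C)[Si](C)(C)OC[C@@]1(C)[C@@H]2[C@@H](O[Si](CC)(CC)CC)CC(=C)[C@H]1C2=[N+]1CCCC1.[O-]S(=O)(=O)C(F)(F)F
F4 | step 8 | ethyl 2-(6-hydroxybicyclo[3.1.1]heptan-6-yl)acetate derived from 13, either C5 epimer | CC(C)(C)[Si](C)(C)OC[C@@]1(C)[C@@H]2[C@@H](O[Si](CC)(CC)CC)CC(=C)[C@H]1C2(O)CC(=O)OCC
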